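Retrosynthetic overview (chromanone numbering O1, C2, C3, C4, C4a, C5–C8, C8a; ring A = carbocycle, ring B = dihydropyranone):
- Target ⇒ C6 prenylation and removal of a C6 formyl blocking group ⇒ C8 geranylation by asymmetric allylic dearomatisation of an aromatic (2S)-6-formyl-5,7-dihydroxy-2,8-dimethylchroman-4-one.
- Key disconnection C2–C3: that chromanone ⇒ an achiral aryl vinyl ether with an ortho acetyl group, closed by a chiral Brønsted acid-catalysed cycloisomerisation that sets C2.
- Enabling feature: ring B is a β-alkoxy ketone (O1–C2–C3–C4=O) fused to ring A through the adjacent carbons C8a and C4a, so C2 can be the carbon of an O1-stabilised oxocarbenium ion and C3 the enol carbon of the C4 ketone, both held on one ring.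
- Vinyl ether ⇒ 2,4,6-trihydroxytoluene: a formyl group at the future C6 makes the future O1 the para hydroxyl for selective O-alkylation, later blocks C6 during dearomatisation, and is finally excised.
- Ring order: ring A is bought as the arene; ring B is formed in step 5; ring A is dearomatised (C8 quaternary centre) in step 6.

Key step: step 5

Assumption: the route is written for the enantiomers of the chiral catalysts in steps 5 and 6 that deliver 7 and 9; dearomatised compounds are drawn as the 5-hydroxy-4,7-dione tautomer of the target.

Step 1
Reactants: 1 2-methylbenzene-1,3,5-triol (2,4,6-trihydroxytoluene)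
Product: 3 2,4,6-trihydroxy-3-methylbenzaldehyde, via aryl iminium chloride 2 (not isolated)
Conditions: POCl3 (1.05 equiv), DMF (1.2 equiv), EtOAc, 0 °C to rt; then H2O, 50 °C
Reagents that add atoms: N,N-dimethylformamide, CN(C)C=O; water, O
Why: Vilsmeier–Haack formylation of the very electron-rich arene at one of its two equivalent free positions; one equivalent of reagent should stop at the monoaldehyde because the iminium group of 2 deactivates the ring, and hydrolysis of 2 releases the aldehyde.

Step 2
Reactants: 3 2,4,6-trihydroxy-3-methylbenzaldehyde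
Product: 4 4-(2-chloroethoxy)-2,6-dihydroxy-3-methylbenzaldehyde
Conditions: BrCH2CH2Cl (1.2 equiv), K2CO3 (1.1 equiv), DMF, rt
Reagents that add atoms: 1-bromo-2-chloroethane, ClCCBr
Why: Williamson ether synthesis (SN2 at the bromide-bearing carbon): the hydroxyl para to the formyl group is the most acidic one and, unlike the two ortho hydroxyls, cannot be tied up in a hydrogen bond to the aldehyde, so it should be alkylated alone, which puts the two-carbon unit of the future C2 on the oxygen lying between the C-methyl carbon and the free ring position.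

Step 3
Reactants: 4 4-(2-chloroethoxy)-2,6-dihydroxy-3-methylbenzaldehyde
Product: 5 3-acetyl-4-(2-chloroethoxy)-2,6-dihydroxy-5-methylbenzaldehyde
Conditions: Ac2O (1.1 equiv), MeSO3H, 40 °C; then ice-water
Reagents that add atoms: acetic anhydride, CC(=O)OC(C)=O
Why: Friedel–Crafts acylation at the only unsubstituted ring carbon, which is ortho or para to all three oxygen donors and meta to the formyl group, so the regiochemistry is fixed; the chelated aldehyde and the primary alkyl chloride should tolerate the acid.

Step 4
Reactants: 5 3-acetyl-4-(2-chloroethoxy)-2,6-dihydroxy-5-methylbenzaldehyde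
Product: 6 3-acetyl-4-(ethenyloxy)-2,6-dihydroxy-5-methylbenzaldehyde
Conditions: KOt-Bu (4 equiv), DMSO–THF, rt; quench into pH 6 phosphate buffer at 0 °C
Reagents that add atoms: none
Why: E2 elimination of HCl from the 2-chloroethyl aryl ether, the standard entry to aryl vinyl ethers; with excess base the phenols and the acetyl group are held as phenoxides and enolate, which shields the aldehyde and ketone from addition, and seven-membered ring alkylation by the enolate should be slower than elimination.

Step 5
Reactants: 6 3-acetyl-4-(ethenyloxy)-2,6-dihydroxy-5-methylbenzaldehyde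
Product: 7 (2S)-5,7-dihydroxy-2,8-dimethyl-4-oxo-3,4-dihydro-2H-chromene-6-carbaldehyde
Conditions: 3,3′-bis(2,4,6-triisopropylphenyl)-1,1′-binaphthyl-2,2′-diyl N-triflylphosphoramide (5 mol%; enantiomer chosen for 2S), 5 Å MS, toluene–CH2Cl2 (0.02 M), −40 to −10 °C
Reagents that add atoms: none
Why: Proposed new method: the chiral acid should protonate the terminal CH2 of the aryl vinyl ether to give the O1=C2 aryloxocarbenium ion paired with the chiral phosphoramidate, and the enol of the ortho acetyl group (C4(OH)=C3H2, hydrogen-bonded to the anion) then adds through C3 to C2, forming the C2–C3 bond and returning the proton to the catalyst; kinetic capture of the cation by the acetyl oxygen is reversible and drains into the same C–C product. The closest known reaction types are the chiral phosphoric acid-catalysed aldol-type addition of enols to oxocarbenium ions generated by protonation of alkyl vinyl ethers, and the enol/oxocarbenium recombination of the Petasis–Ferrier rearrangement and the silyl enol ether Prins cyclisation, which give tetrahydropyran-4-ones; an aryl vinyl ether closing a chromanone ring has not been shown. Ring B closes in a 6-(enolendo)-endo-trig mode. The new C2 centre is set by catalyst control alone: the chiral counteranion shields one face of the planar oxocarbenium ion in the hydrogen-bonded ion pair, and the substrate carries no stereocentre. The step needs C-protonation of the vinyl ether to win over activation of the acetyl carbonyl (which would let the vinyl CH2 attack C4 in a Prins-type closure) and over hydrolysis: the acetyl carbonyl is deactivated by chelation to the neighbouring hydroxyl and by the electron-rich ring, sieves exclude water, the arene has no free position for Friedel–Crafts capture, and the direction of ring closure is fixed because the vinyl group sits on the one oxygen flanked by the C-methyl and C-acetyl carbons.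

Step 6
Reactants: 7 (2S)-5,7-dihydroxy-2,8-dimethyl-4-oxo-3,4-dihydro-2H-chromene-6-carbaldehyde; 8 geranyl acetate
Product: 9 (2S,8R)-8-[(2E)-3,7-dimethylocta-2,6-dien-1-yl]-5-hydroxy-2,8-dimethyl-4,7-dioxo-3,4,7,8-tetrahydro-2H-chromene-6-carbaldehyde
Conditions: Pd2(dba)3·CHCl3 (2.5 mol%), ANDEN-phenyl Trost ligand (7.5 mol%; enantiomer chosen for the 8R configuration), Et3N (1.1 equiv), CH2Cl2, rt; aq. citric acid work-up
Reagents that add atoms: none
Why: Palladium-catalysed asymmetric allylic alkylation run as a dearomatisation (Tsuji–Trost type): the phenoxide of 7 attacks the unsubstituted terminus of the π-geranyl palladium complex through C8, the only nucleophilic ring carbon left (C6 is blocked and deactivated by the formyl group and O-allylation is reversible under zerovalent palladium), and the chiral ligand pocket selects the face of the planar nucleophile, whose two flanks (ring-ether side C8a–O1 against phenoxide side C7–O) differ strongly, so that C8 should be set as R under catalyst control irrespective of the remote C2 centre.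

Step 7
Reactants: 9 (2S,8R)-8-[(2E)-3,7-dimethylocta-2,6-dien-1-yl]-5-hydroxy-2,8-dimethyl-4,7-dioxo-3,4,7,8-tetrahydro-2H-chromene-6-carbaldehyde
Product: 10 (2S,8R)-8-[(2E)-3,7-dimethylocta-2,6-dien-1-yl]-5-hydroxy-2,8-dimethyl-2,3-dihydro-4H-chromene-4,7(8H)-dione
Conditions: THF–H2O–AcOH (3:1:1), 40 °C
Reagents that add atoms: none
Why: Retro-Claisen type hydrolytic deformylation of the 2-formyl-1,3-dicarbonyl unit: water adds to the aldehyde and the C6–CHO bond breaks with the stabilised ring A dienol as leaving group, while the far less electrophilic C4 ketone of ring B, the trisubstituted alkenes and the C2 centre should not be touched by the weak acid.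

Step 8
Reactants: 10 (2S,8R)-8-[(2E)-3,7-dimethylocta-2,6-dien-1-yl]-5-hydroxy-2,8-dimethyl-2,3-dihydro-4H-chromene-4,7(8H)-dione; 11 prenyl acetate
Product: 12 (2S,8R)-8-[(2E)-3,7-dimethylocta-2,6-dien-1-yl]-5-hydroxy-2,8-dimethyl-6-(3-methylbut-2-en-1-yl)-2,3-dihydro-4H-chromene-4,7(8H)-dione (target)
Conditions: Pd(PPh3)4 (5 mol%), Et3N (1.1 equiv), THF, 40 °C; 11 (1.0 equiv) added slowly
Reagents that add atoms: none
Why: Tsuji–Trost allylic alkylation of the cyclic 1,3-dicarbonyl anion at C6, its only C–H carbon: attack on the unsubstituted terminus of the π-prenyl palladium complex should give the linear prenyl group, O-allylation is reversible under the catalyst, and slow addition of one equivalent of 11 limits a second alkylation.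

Compound list
1 | 2-methylbenzene-1,3,5-triol (2,4,6-trihydroxytoluene) | Cc1c(O)cc(O)cc1O | starting material
2 | (2,4,6-trihydroxy-3-methylbenzylidene)dimethylammonium chloride (aryl iminium chloride) | C[N+](C)=Cc1c(O)cc(O)c(C)c1O.[Cl-] | intermediate
3 | 2,4,6-trihydroxy-3-methylbenzaldehyde | Cc1c(O)cc(O)c(C=O)c1O | intermediate
4 | 4-(2-chloroethoxy)-2,6-dihydroxy-3-methylbenzaldehyde | Cc1c(OCCCl)cc(O)c(C=O)c1O | intermediate
5 | 3-acetyl-4-(2-chloroethoxy)-2,6-dihydroxy-5-methylbenzaldehyde | CC(=O)c1c(O)c(C=O)c(O)c(C)c1OCCCl | intermediate
6 | 3-acetyl-4-(ethenyloxy)-2,6-dihydroxy-5-methylbenzaldehyde | CC(=O)c1c(O)c(C=O)c(O)c(C)c1OC=C | intermediate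
7 | (2S)-5,7-dihydroxy-2,8-dimethyl-4-oxo-3,4-dihydro-2H-chromene-6-carbaldehyde | Cc1c(O)c(C=O)c(O)c2c1O[C@@H](C)CC2=O | intermediate
8 | geranyl acetate, (2E)-3,7-dimethylocta-2,6-dien-1-yl acetate | CC(C)=CCC/C(C)=C/COC(C)=O | starting material
9 | (2S,8R)-8-[(2E)-3,7-dimethylocta-2,6-dien-1-yl]-5-hydroxy-2,8-dimethyl-4,7-dioxo-3,4,7,8-tetrahydro-2H-chromene-6-carbaldehyde | CC(C)=CCC/C(C)=C/C[C@@]1(C)C(=O)C(C=O)=C(O)C2=C1O[C@@H](C)CC2=O | intermediate
10 | (2S,8R)-8-[(2E)-3,7-dimethylocta-2,6-dien-1-yl]-5-hydroxy-2,8-dimethyl-2,3-dihydro-4H-chromene-4,7(8H)-dione | CC(C)=CCC/C(C)=C/C[C@@]1(C)C(=O)C=C(O)C2=C1O[C@@H](C)CC2=O | intermediate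
11 | prenyl acetate, 3-methylbut-2-en-1-yl acetate | CC(C)=CCOC(C)=O | starting material
12 | (2S,8R)-8-[(2E)-3,7-dimethylocta-2,6-dien-1-yl]-5-hydroxy-2,8-dimethyl-6-(3-methylbut-2-en-1-yl)-2,3-dihydro-4H-chromene-4,7(8H)-dione | CC(C)=CCC/C(C)=C/C[C@@]1(C)C(=O)C(CC=C(C)C)=C(O)C2=C1O[C@@H](C)CC2=O | target

Total step count: 8. Longest linear sequence: 8 steps (1 to 12); 8 and 11 are bought.

Steps most likely to fail

Step 5 (Proposed new method). The ion pair may give insufficient face discrimination at C2. The vinyl group may also be lost by hydrolysis, or the Prins-type closure through the activated acetyl carbonyl may compete before the C2–C3 bond forms. The fallback uses known chiral-pool chemistry and closes ring B at C4–C4a instead. It sets out from 3 and comes back to the route at 7. Mitsunobu etherification of the para hydroxyl of 3 with ethyl (R)-3-hydroxybutanoate (PPh3, DIAD, THF, 0 °C; inversion at the carbinol carbon) should give ethyl (3S)-3-(4-formyl-3,5-dihydroxy-2-methylphenoxy)butanoate F1. Saponification (LiOH, THF–H2O) gives (3S)-3-(4-formyl-3,5-dihydroxy-2-methylphenoxy)butanoic acid F2. Intramolecular Friedel–Crafts acylation at the only free ring position (P2O5–MeSO3H, rt) then closes ring B and delivers 7.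

Step 6. Facial selectivity at C8 under catalyst control may be poor, kinetic O-geranylation may fail to revert, or the E geometry may erode through π–σ–π isomerisation of the geranyl palladium complex. The fallback sets out from 7 and comes back at 9. Uncatalysed C-alkylation of the phenoxide with geranyl bromide (aq. KOH, toluene, 0 °C; SN2, alkene geometry untouched) should give 9 together with its C8 epimer, (2S,8S)-8-[(2E)-3,7-dimethylocta-2,6-dien-1-yl]-5-hydroxy-2,8-dimethyl-4,7-dioxo-3,4,7,8-tetrahydro-2H-chromene-6-carbaldehyde F3. Because C2 is already fixed, the two are diastereomers and are separated by chromatography.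

Step 8. A second alkylation may give the 6,6-diprenyl compound, and O-prenylation may not revert. The fallback sets out from 10 and comes back at 12. It is an organocatalytic three-component reductive alkylation (3-methylbut-2-enal, Hantzsch ester, L-proline cat., CH2Cl2, rt). Knoevenagel condensation at C6 gives (2S,8R)-8-[(2E)-3,7-dimethylocta-2,6-dien-1-yl]-2,8-dimethyl-6-(3-methylbut-2-en-1-ylidene)-2,3-dihydro-4H-chromene-4,5,7(6H,8H)-trione F4 (not isolated, exocyclic alkene geometry immaterial). Conjugate hydride transfer from the dihydropyridine to the exocyclic carbon then gives 12. O-alkylation and double alkylation are excluded by construction.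

Further compounds
F1 | step 5 | ethyl (3S)-3-(4-formyl-3,5-dihydroxy-2-methylphenoxy)butanoate | Cc1c(O[C@@H](C)CC(=O)OCC)cc(O)c(C=O)c1O
F2 | step 5 | (3S)-3-(4-formyl-3,5-dihydroxy-2-methylphenoxy)butanoic acid | Cc1c(O[C@@H](C)CC(=O)O)cc(O)c(C=O)c1O
F3 | step 6 | (2S,8S)-8-[(2E)-3,7-dimethylocta-2,6-dien-1-yl]-5-hydroxy-2,8-dimethyl-4,7-dioxo-3,4,7,8-tetrahydro-2H-chromene-6-carbaldehyde | CC(C)=CCC/C(C)=C/C[C@]1(C)C(=O)C(C=O)=C(O)C2=C1O[C@@H](C)CC2=O
F4 | step 8 | (2S,8R)-8-[(2E)-3,7-dimethylocta-2,6-dien-1-yl]-2,8-dimethyl-6-(3-methylbut-2-en-1-ylidene)-2,3-dihydro-4H-chromene-4,5,7(6H,8H)-trione | CC(C)=CCC/C(C)=C/C[C@@]1(C)C(=O)C(=CC=C(C)C)C(=O)C2=C1O[C@@H](C)CC2=O
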